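**The trap.** A product curve lying flat below full yield looks like a reaction that stopped early. But the starting material reads 0.1% at 3.00 d in the epsilon run and 0% at 2.50 d in the eta run, so we read each plateau as a split between two channels. The new flask holds more protic impurity than either run, and we want the new split.

| flask | starting material | coupling partner | protic impurity | free catalyst | remark | time |
|---|---|---|---|---|---|---|
| epsilon | 0.089 M | 0.089 M | 0.044 M | 0.44 mM | run made earlier |  |
| eta | 0.089 M | 0.089 M | 0.067 M | 0.44 mM | run made earlier |  |
| flask | 0.089 M | 0.0890 M | 0.0890 M | 0.44 mM |  | 15 d |

| run | time / d | starting material / % | product / % |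
|---|---|---|---|
| epsilon | 1.04 | 8.1 | 75.3 |
| epsilon | 3.00 | 0.1 | 82.5 |
| epsilon | 5.00 | 0.1 | 81.8 |
| epsilon | 8.00 | 0.5 | 83.0 |
| epsilon | 12.0 | 0 | 82.6 |
| epsilon | 15.0 | 0.3 | 81.8 |
| eta | 2.50 | 0 | 75.4 |
| eta | 5.00 | 0 | 75.6 |
| eta | 8.00 | 0 | 74.6 |
| eta | 10.0 | 0 | 76.1 |
| eta | 12.0 | 0.7 | 74.8 |
| eta | 15.0 | 0.7 | 75.6 |

(standard deviation of a reading: 0.5 percentage points)

1. at 15 d, what has stopped the reaction, if anything has (the coupling partner has run out first / forward and back rates have come level / no working catalyst is left / it is still moving / all of the starting material has reacted)
2. conversion of starting material at 15 d
3. amount of product at 15 d, in percent of the starting material charged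
4. amount of product if the flask were left three thousand times as long, in percent of the starting material charged

- the reaction counts as stopped when no species that holds the starting material changes by six tenths of a point or more over the second half of the time

**The rate ratio.** We follow the rate of making product over the rate of losing starting material. Falling starting material seems to slow both by the same factor: the epsilon plateau reads 82.3% product, so the lost share of what had reacted in epsilon is 17.7% there and 18.1% at 1.04 d. We suppose that the loss rate follows [protic impurity], and that each loss uses up one impurity. Eta's plateau reads 75.4%.

**Split constant.** Multiply the rate ratio by the mean [protic impurity], taken as the charge less half the amount lost. Epsilon gives 0.169 M and eta 0.171 M. Their mean is our split constant, a kind of selectivity factor: 0.170 M.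

**Two rounds.** With the flask's impurity held at its charge, the ratio is 1.91, giving 65.6% product. But that loss uses up impurity, slowing the loss rate on average by a factor 0.828. The ratio rises to 2.31, and our answer is 69.7%.

**The forecast.** It says all of the starting material has reacted, with 100% conversion, 70% product at the asked time and 70% in the long run: “The plateaus are flat, with no sign of drift, so waiting longer changes nothing.”

**The result.** The flask gives 69.9% product at 100% conversion, and 69.9% in the long run: all of the starting material has reacted. The forecast holds. The protic impurity ends at 70% of its charge. Reckoned from this flask's own yield, the split constant is 0.175 M, against the 0.170 M we carried.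

    starting material + free catalyst → catalyst intermediate A (k = 6.60 M⁻¹ min⁻¹)
    coupling partner + catalyst intermediate A → catalyst intermediate B (k = 5.90 M⁻¹ min⁻¹)
    catalyst intermediate B ⇌ catalyst intermediate C (K = 0.630, k = 1.50 min⁻¹)
    catalyst intermediate C → free catalyst + product (k = 3.20 min⁻¹)
    starting material + protic impurity → quenched substrate (k = 0.00790 M⁻¹ min⁻¹)

**A neighbour.** Charge 0.15 M of starting material instead. Putting the same first answer back gives a ratio of 2.69, which asks for 0.109 M of product, more than the 0.0890 M of coupling partner charged. So the partner should be the limiting reagent, with product near 59.3%. The computed neighbour gives 59.3%, with 0% of its coupling partner left.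

The earlier runs and the new flask were generated by integration with constants of no real substance; the scatter is artificial.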